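**Retrosynthetic overview**
1. The target is an achiral isoflavone: a 7-methoxychromone (rings A/C) carrying at C3 a 5-methoxy-2,2-dimethyl-2H-chromene (rings B/D).
2. The γ-pyrone C ring is closed last, by O1–C2 cyclodehydration of a 2-aryl-3-(2-hydroxyaryl)-3-oxopropanal once its MOM group is removed.
3. The C3–C1′ bond is the new step: acid-catalysed insertion of the diazo carbon of an aryl diazomethyl ketone into the aryl–CHO bond of the B/D aldehyde (1,2-aryl shift, loss of N2).
4. The B/D aldehyde comes from angular chromenylation of 2,4-dihydroxybenzaldehyde with prenal (D ring formed first), then O-methylation.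
5. The A-ring piece is paeonol, converted to its MOM ether and then to the diazomethyl ketone. Ring order: D, then C; A and B are bought as arenes.

Assumption: the target SMILES has no stereocentre and its C3–C1′ axis is not configurationally stable, so "single enantiomer" is read as the constitution as drawn.
Assumption: building blocks that bring skeletal carbon are numbered; simple reagents are named with SMILES in their step and not numbered.

**Route**

Step 1
Reactants: 1 2,4-dihydroxybenzaldehyde; 2 3-methylbut-2-enal (prenal)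
Product: 3 5-hydroxy-2,2-dimethyl-2H-chromene-6-carbaldehyde
Conditions: 2 (2 equiv), pyridine, 140 °C, sealed tube, 24 h
Reagents that add atoms: none
Why: Formal [3+3] chromenylation (Knoevenagel-type C-alkylation at C3, dehydration to an o-quinone methide, oxa-6π electrocyclisation); the 2-OH is held in a hydrogen bond to the CHO, so the free 4-OH closes the ring and the bond fixation of that chelate sends the new C–C bond to C3, giving the angular isomer.

Step 2
Reactants: 3 5-hydroxy-2,2-dimethyl-2H-chromene-6-carbaldehyde
Product: 4 5-methoxy-2,2-dimethyl-2H-chromene-6-carbaldehyde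
Conditions: MeI (3 equiv), K2CO3, DMF, 40 °C
Reagents that add atoms: iodomethane, CI
Why: Williamson O-methylation of the only phenol (chelated, hence polar solvent and gentle warming); the aldehyde and chromene alkene are inert to these conditions.

Step 3
Reactants: 5 1-(2-hydroxy-4-methoxyphenyl)ethan-1-one (paeonol)
Product: 6 1-[4-methoxy-2-(methoxymethoxy)phenyl]ethan-1-one
Conditions: NaH (1.1 equiv), MOMCl (1.2 equiv), THF/DMF, 0 °C to rt
Reagents that add atoms: chloromethyl methyl ether, COCCl
Why: Williamson-type O-alkylation of the sodium phenoxide masks the phenol, which would otherwise quench the enolate in step 4 and trap the diazo ketone as a benzofuranone in step 5.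

Step 4
Reactants: 6 1-[4-methoxy-2-(methoxymethoxy)phenyl]ethan-1-one
Product: 8 2-diazo-1-[4-methoxy-2-(methoxymethoxy)phenyl]ethan-1-one, via trifluoroacetyl diketone 7 (not isolated)
Conditions: LiHMDS (1.1 equiv), THF, −78 °C; CF3CO2CH2CF3 (1.2 equiv), −78 °C; 5% aq. HCl work-up; crude 7, MsN3 (1.5 equiv), Et3N (1.5 equiv), H2O (1 equiv), MeCN, rt
Reagents that add atoms: methanesulfonyl azide, CS(=O)(=O)N=[N+]=[N-] (both diazo nitrogens of 8); 2,2,2-trifluoroethyl trifluoroacetate, O=C(OCC(F)(F)F)C(F)(F)F (its CF3CO group is in 7 only)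
Why: Claisen trifluoroacetylation of the kinetic lithium enolate followed by Regitz-type detrifluoroacetylative diazo transfer is the standard conversion of an aryl methyl ketone into its diazomethyl ketone, and the MOM and methyl ethers are inert to both stages.

Step 5
Reactants: 4 5-methoxy-2,2-dimethyl-2H-chromene-6-carbaldehyde; 8 2-diazo-1-[4-methoxy-2-(methoxymethoxy)phenyl]ethan-1-one
Product: 9 (Z)-3-hydroxy-1-[4-methoxy-2-(methoxymethoxy)phenyl]-2-(5-methoxy-2,2-dimethyl-2H-chromen-6-yl)prop-2-en-1-one
Conditions: HBF4·OEt2 (15 mol%), CH2Cl2, −78 °C; 8 (1.4 equiv) added over 2 h; −78 to −30 °C; sat. NaHCO3 quench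
Reagents that add atoms: none
Why: Proposed new method: acid-catalysed formal insertion of the diazo carbon of an aryl diazomethyl ketone into an aryl–CHO bond. The protonated aldehyde 4 is attacked by the nucleophilic diazo carbon of 8 to give a β-hydroxy-α-diazonium ketone; the 2-methoxy-4-alkoxyaryl group, anti-periplanar to N2 and a far better migrating group than H, shifts to the diazonium carbon as N2 leaves through a phenonium-like transition state stabilised by both ring oxygens. This forms the C3–C1′ bond and leaves the old aldehyde carbon as the formyl (enol) carbon, the future C2. Epoxide formation by O-attack funnels to the same product by acid-induced aroyl shift, and the hydride-shift (Roskamp) path to the 1,3-diketone is disfavoured for so electron-rich an aryl group. Slow addition of 8 at −78 °C keeps C-protonation of the diazo ketone low, and catalytic acid at low temperature spares the chromene alkene and the MOM ether. The closest known reaction type is the Brønsted-acid-catalysed aryl-migrating homologation of aromatic aldehydes with alkyl diazoacetates to 3-hydroxy-2-arylacrylates; to my knowledge it has not been shown with a diazomethyl aryl ketone, nor used as an isoflavone construction. No stereocentre is formed.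

Step 6
Reactants: 9 (Z)-3-hydroxy-1-[4-methoxy-2-(methoxymethoxy)phenyl]-2-(5-methoxy-2,2-dimethyl-2H-chromen-6-yl)prop-2-en-1-one
Product: 12 7-methoxy-3-(5-methoxy-2,2-dimethyl-2H-chromen-6-yl)-4H-chromen-4-one, via free phenol ketoaldehyde 10 (not isolated), via 2-hydroxyisoflavanone 11 (not isolated)
Conditions: HCl (1.25 M in MeOH), THF, 45 °C
Reagents that add atoms: none
Why: Acid-catalysed acetal exchange removes the MOM group, the freed phenol adds to the formyl (enol) carbon to give the cyclic hemiacetal, and E1-type dehydration gives the γ-pyrone (the classical formyl-deoxybenzoin closure to an isoflavone); aryl methyl ethers and the 2,2-dimethylchromene tolerate dilute methanolic HCl at this temperature.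

**Compound list**
1 | 2,4-dihydroxybenzaldehyde | O=Cc1ccc(O)cc1O | starting material
2 | 3-methylbut-2-enal (prenal) | CC(C)=CC=O | starting material
3 | 5-hydroxy-2,2-dimethyl-2H-chromene-6-carbaldehyde | CC1(C)C=Cc2c(O)c(C=O)ccc2O1 | intermediate
4 | 5-methoxy-2,2-dimethyl-2H-chromene-6-carbaldehyde | CC1(C)C=Cc2c(OC)c(C=O)ccc2O1 | intermediate
5 | 1-(2-hydroxy-4-methoxyphenyl)ethan-1-one (paeonol) | CC(=O)c1ccc(OC)cc1O | starting material
6 | 1-[4-methoxy-2-(methoxymethoxy)phenyl]ethan-1-one | CC(=O)c1ccc(OC)cc1OCOC | intermediate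
7 | trifluoroacetyl diketone: 4,4,4-trifluoro-1-[4-methoxy-2-(methoxymethoxy)phenyl]butane-1,3-dione (not isolated) | O=C(CC(=O)C(F)(F)F)c1ccc(OC)cc1OCOC | intermediate
8 | 2-diazo-1-[4-methoxy-2-(methoxymethoxy)phenyl]ethan-1-one | [N-]=[N+]=CC(=O)c1ccc(OC)cc1OCOC | intermediate
9 | (Z)-3-hydroxy-1-[4-methoxy-2-(methoxymethoxy)phenyl]-2-(5-methoxy-2,2-dimethyl-2H-chromen-6-yl)prop-2-en-1-one (hydrogen-bonded enol of the 3-oxopropanal) | O/C=C(/c1ccc2OC(C)(C)C=Cc2c1OC)C(=O)c1ccc(OC)cc1OCOC | intermediate
10 | free phenol ketoaldehyde: (Z)-3-hydroxy-1-(2-hydroxy-4-methoxyphenyl)-2-(5-methoxy-2,2-dimethyl-2H-chromen-6-yl)prop-2-en-1-one (not isolated) | O/C=C(/c1ccc2OC(C)(C)C=Cc2c1OC)C(=O)c1ccc(OC)cc1O | intermediate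
11 | 2-hydroxyisoflavanone: 2-hydroxy-7-methoxy-3-(5-methoxy-2,2-dimethyl-2H-chromen-6-yl)chroman-4-one (not isolated; racemic mixture of C2/C3 diastereomers, both centres lost on dehydration, so none is specified) | COc1ccc2C(=O)C(c3ccc4OC(C)(C)C=Cc4c3OC)C(O)Oc2c1 | intermediate
12 | 7-methoxy-3-(5-methoxy-2,2-dimethyl-2H-chromen-6-yl)-4H-chromen-4-one | COc1ccc2c(=O)c(-c3ccc4c(c3OC)C=CC(C)(C)O4)coc2c1 | target

**Totals**
Total step count: 6.
Longest linear sequence: 4 steps (1 → 3 → 4 → 9 → 12, or 5 → 6 → 8 → 9 → 12).

**Three steps most likely to fail**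

Step 5 (the proposed new step). Likely failures are acid-induced loss of N2 from 8 with participation of the ortho oxygen (giving 6-methoxybenzofuran-3(2H)-one), or hydride shift to the 1,3-diketone, which would end as the isomeric flavone. The fallback is the known epoxide route to formyl deoxybenzoins; it sets out from 4 (together with 6, already in hand) and comes back at 9. Claisen–Schmidt condensation of 4 with 6 (KOH, EtOH, rt) gives the chalcone (E)-1-[4-methoxy-2-(methoxymethoxy)phenyl]-3-(5-methoxy-2,2-dimethyl-2H-chromen-6-yl)prop-2-en-1-one F1. Weitz–Scheffer epoxidation (30% H2O2, cat. NaOH, MeOH/THF, 0 °C) is nucleophilic and leaves the electron-rich chromene alkene alone; it gives the racemic trans-epoxide [(2R,3S)-3-(5-methoxy-2,2-dimethyl-2H-chromen-6-yl)oxiran-2-yl][4-methoxy-2-(methoxymethoxy)phenyl]methanone F2. BF3·OEt2 (0.5 equiv, CH2Cl2, −20 °C, minutes) opens the epoxide at the benzylic carbon and the aroyl group shifts (House–Meinwald rearrangement) to give 9. Any MOM loss after the rearrangement is harmless, since step 6 removes it anyway.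

Step 1. Likely failures are a modest yield, the linear isomer, or prenal self-condensation. The fallback changes the ring construction to a propargyl Claisen sequence; it sets out from 1 and comes back at 3. Selective O-alkylation of the non-chelated 4-OH of 1 with 3-chloro-3-methylbut-1-yne (K2CO3, cat. KI, cat. CuI, acetone, 60 °C) gives 2-hydroxy-4-[(2-methylbut-3-yn-2-yl)oxy]benzaldehyde F3. Heating in N,N-diethylaniline (190 °C) brings about aromatic propargyl Claisen rearrangement to C3, [1,5]-H shift and oxa-6π electrocyclisation, giving 3.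

Step 6. The likely failure is acid methanolysis of the formyl group (retro-Claisen deformylation) before ring closure. The fallback accepts the deformylation and closes the ring by the deoxybenzoin method; it sets out from 9 and comes back at 12. K2CO3 (cat.) in MeOH at rt cleaves the formyl group cleanly to the deoxybenzoin 1-[4-methoxy-2-(methoxymethoxy)phenyl]-2-(5-methoxy-2,2-dimethyl-2H-chromen-6-yl)ethan-1-one F4. The MOM group ortho to the ketone of this robust compound is removed with p-TsOH (cat.) in MeOH at 40 °C, giving 1-(2-hydroxy-4-methoxyphenyl)-2-(5-methoxy-2,2-dimethyl-2H-chromen-6-yl)ethan-1-one F5. N,N-dimethylformamide dimethyl acetal (COC(OC)N(C)C, toluene, 90 °C) puts the C2 carbon back as the enaminone (E)-3-(dimethylamino)-1-(2-hydroxy-4-methoxyphenyl)-2-(5-methoxy-2,2-dimethyl-2H-chromen-6-yl)prop-2-en-1-one F6, which is not isolated and closes by addition–elimination of the phenol to give 12.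

**Further compounds**
F1 | step 5 | (E)-1-[4-methoxy-2-(methoxymethoxy)phenyl]-3-(5-methoxy-2,2-dimethyl-2H-chromen-6-yl)prop-2-en-1-one | COCOc1cc(OC)ccc1C(=O)/C=C/c1ccc2OC(C)(C)C=Cc2c1OC
F2 | step 5 | rac-[(2R,3S)-3-(5-methoxy-2,2-dimethyl-2H-chromen-6-yl)oxiran-2-yl][4-methoxy-2-(methoxymethoxy)phenyl]methanone (trans; one enantiomer of the racemate drawn) | O=C(c1ccc(OC)cc1OCOC)[C@@H]1O[C@H]1c1ccc2OC(C)(C)C=Cc2c1OC
F3 | step 1 | 2-hydroxy-4-[(2-methylbut-3-yn-2-yl)oxy]benzaldehyde | C#CC(C)(C)Oc1ccc(C=O)c(O)c1
F4 | step 6 | 1-[4-methoxy-2-(methoxymethoxy)phenyl]-2-(5-methoxy-2,2-dimethyl-2H-chromen-6-yl)ethan-1-one | COCOc1cc(OC)ccc1C(=O)Cc1ccc2OC(C)(C)C=Cc2c1OC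
F5 | step 6 | 1-(2-hydroxy-4-methoxyphenyl)-2-(5-methoxy-2,2-dimethyl-2H-chromen-6-yl)ethan-1-one | COc1ccc(C(=O)Cc2ccc3OC(C)(C)C=Cc3c2OC)c(O)c1
F6 | step 6 | (E)-3-(dimethylamino)-1-(2-hydroxy-4-methoxyphenyl)-2-(5-methoxy-2,2-dimethyl-2H-chromen-6-yl)prop-2-en-1-one (not isolated) | CN(C)/C=C(/C(=O)c1ccc(OC)cc1O)c1ccc2OC(C)(C)C=Cc2c1OC
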